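The ten-membered carbocycle is disconnected at C1–C10, the bond that joins the C1 carbinol to C10 of the exocyclic C10=C14 methylene; the key step exploits this allylic alcohol motif of the ten-membered ring. An intramolecular Nozaki–Hiyama–Kishi coupling of a C10 alkenyl bromide with a C1 aldehyde should close the ring, create the C1 stereocentre under ligand control and release the unprotected target in one operation. Its precursor is an open chain that already holds the C6–C7–C11–C12 butenolide, both acetates, the Z C4=C5 olefin and the C6 and C8 stereocentres. The butenolide comes from a Z-bromoenal by asymmetric alkynylation and a cuprate addition, iodination and lactonization cascade.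

Key step: step 11

Remark: the C4=C5 double bond is read from the SMILES as Z (C3 and C6 cis) and is built as such; chiral ligands are specified by the aldehyde face they are chosen to address, and the enantiomer that does so would be confirmed on a model aldehyde.

Step 1
Reactants: 1 but-2-yn-1-ol
Product: 3 (2Z)-3-bromobut-2-en-1-ol, via cyclic sodium alkenylaluminate 2 (not isolated)
Conditions: NaAlH2(OCH2CH2OCH3)2 (Red-Al), THF, 0 °C to rt; then N-bromosuccinimide, -78 to 0 °C
Reagents that add atoms: N-bromosuccinimide, O=C1CCC(=O)N1Br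
Why: Hydroxyl-directed trans-hydroalumination places aluminium on C3 in a five-membered oxaaluminate, and bromodealumination with retention fixes the Z geometry (CH2OH cis to Br) that later becomes the Z C4=C5 olefin.

Step 2
Reactants: 3 (2Z)-3-bromobut-2-en-1-ol
Product: 4 (2Z)-3-bromobut-2-enal
Conditions: activated MnO2, CH2Cl2, rt, dark; used at once
Reagents that add atoms: none
Why: Allylic oxidation with MnO2 is neutral and should give the enal without Z to E isomerization.

Step 3
Reactants: 4 (2Z)-3-bromobut-2-enal; 5 methyl prop-2-ynoate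
Product: 7 methyl (4R,5Z)-6-bromo-4-hydroxyhept-5-en-2-ynoate, via methylzinc acetylide 6 (not isolated)
Conditions: Me2Zn, ProPhenol ligand (enantiomer directing Si-face addition), Ph3PO, toluene, 4 °C
Reagents that add atoms: none
Why: The dinuclear zinc–ProPhenol catalysed 1,2-addition of a zinc acetylide to an enal (asymmetric alkynylation) should set C6 as R by reagent-controlled Si-face attack.

Step 4
Reactants: 7 methyl (4R,5Z)-6-bromo-4-hydroxyhept-5-en-2-ynoate
Product: 9 (5R)-5-[(1Z)-2-bromoprop-1-en-1-yl]-4-ethenyl-3-iodofuran-2(5H)-one, via iodo hydroxy dienoate 8 (not isolated)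
Conditions: CH2=CHMgBr (4 equiv), CuI (1.5 equiv), THF, -78 °C; then I2, -78 to -20 °C; aq. NH4Cl/Na2S2O3, rt
Reagents that add atoms: vinylmagnesium bromide, C=C[Mg]Br; iodine, II
Why: syn-Carbocupration of the ynoate puts vinyl on C7 and copper on C11, iodinolysis with retention gives the 2-iodo dienoate whose ester is cis to the C6 alkoxide and lactonizes, so the tetrasubstituted butenolide forms with C6 untouched (conjugate addition, electrophilic trapping, lactonization).

Step 5
Reactants: 9 (5R)-5-[(1Z)-2-bromoprop-1-en-1-yl]-4-ethenyl-3-iodofuran-2(5H)-one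
Product: 11 (5R)-5-[(1Z)-2-bromoprop-1-en-1-yl]-3-{[(tert-butyldimethylsilyl)oxy]methyl}-4-ethenylfuran-2(5H)-one, via hydroxymethyl butenolide 10 (not isolated)
Conditions: Bu3SnCH2OH, Pd2(dba)3 (cat.), AsPh3, CuI (cat.), NMP, 50 °C; then TBSCl, imidazole, rt
Reagents that add atoms: (tributylstannyl)methanol, CCCC[Sn](CO)(CCCC)CCCC; tert-butyldimethylsilyl chloride, CC(C)(C)[Si](C)(C)Cl
Why: Stille coupling transfers the hydroxymethyl group (C13) to the 2-iodoenoate much faster than palladium inserts into the unactivated alkenyl bromide, and in-flask silylation masks the alcohol before an aldehyde appears at C8.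

Step 6
Reactants: 11 (5R)-5-[(1Z)-2-bromoprop-1-en-1-yl]-3-{[(tert-butyldimethylsilyl)oxy]methyl}-4-ethenylfuran-2(5H)-one
Product: 13 (2R)-2-[(1Z)-2-bromoprop-1-en-1-yl]-4-{[(tert-butyldimethylsilyl)oxy]methyl}-5-oxo-2,5-dihydrofuran-3-carbaldehyde, via diol 12 (not isolated)
Conditions: OsO4 (cat.), NaIO4, 2,6-lutidine, dioxane/H2O, rt
Reagents that add atoms: osmium tetroxide, O=[Os](=O)(=O)=O; sodium periodate, [Na+].[O-]I(=O)(=O)=O
Why: Lemieux–Johnson cleavage should attack only the terminal vinyl group, because the alkenyl bromide and the tetrasubstituted butenolide olefin are electron-poor and hindered, and so unveils the C8 aldehyde.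

Step 7
Reactants: 13 (2R)-2-[(1Z)-2-bromoprop-1-en-1-yl]-4-{[(tert-butyldimethylsilyl)oxy]methyl}-5-oxo-2,5-dihydrofuran-3-carbaldehyde; 14 [2-(1,3-dioxolan-2-yl)ethyl]zinc bromide
Product: 15 (2R)-4-{[(tert-butyldimethylsilyl)oxy]methyl}-2-[(1Z)-4-(1,3-dioxolan-2-yl)-2-methylbut-1-en-1-yl]-5-oxo-2,5-dihydrofuran-3-carbaldehyde
Conditions: Pd(PtBu3)2 (cat.), THF/NMP, rt
Reagents that add atoms: none
Why: Negishi coupling of the alkenyl bromide with a salt-free alkylzinc halide proceeds with retention of the Z geometry and should leave the aldehyde alone, since alkylzinc halides add to carbonyl groups only under Lewis acid activation.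

Step 8
Reactants: 15 (2R)-4-{[(tert-butyldimethylsilyl)oxy]methyl}-2-[(1Z)-4-(1,3-dioxolan-2-yl)-2-methylbut-1-en-1-yl]-5-oxo-2,5-dihydrofuran-3-carbaldehyde; 16 2,3-dibromoprop-1-ene
Product: 18 (5R)-4-[(1S)-3-bromo-1-hydroxybut-3-en-1-yl]-3-{[(tert-butyldimethylsilyl)oxy]methyl}-5-[(1Z)-4-(1,3-dioxolan-2-yl)-2-methylbut-1-en-1-yl]furan-2(5H)-one, via 2-bromoallylchromium dichloride 17 (not isolated)
Conditions: CrCl2 (nickel-free), N-[2-(4-isopropyl-4,5-dihydrooxazol-2-yl)phenyl]methanesulfonamide (enantiomer directing Si-face addition), Et3N, THF, 0 °C to rt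
Reagents that add atoms: none
Why: Divalent chromium reduces only the allylic C–Br bond, and the 2-bromoallylchromium held by the chiral sulfonamide adds to the Si face of the aldehyde (asymmetric Nozaki–Hiyama 2-haloallylation), which should set C8 as S under reagent control and keep the new alkenyl bromide intact.

Step 9
Reactants: 18 (5R)-4-[(1S)-3-bromo-1-hydroxybut-3-en-1-yl]-3-{[(tert-butyldimethylsilyl)oxy]methyl}-5-[(1Z)-4-(1,3-dioxolan-2-yl)-2-methylbut-1-en-1-yl]furan-2(5H)-one
Product: 20 (1S)-1-{(2R)-4-(acetoxymethyl)-2-[(1Z)-4-(1,3-dioxolan-2-yl)-2-methylbut-1-en-1-yl]-5-oxo-2,5-dihydrofuran-3-yl}-3-bromobut-3-en-1-yl acetate, via diol 19 (not isolated)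
Conditions: HF·pyridine, THF, 0 °C; then Ac2O, pyridine, DMAP (cat.), rt
Reagents that add atoms: acetic anhydride, CC(=O)OC(C)=O
Why: Fluoride-mediated desilylation followed by DMAP-catalysed acylation installs the C8 and C13 acetates together, with retention at C8 because its C–O bond is not touched.

Step 10
Reactants: 20 (1S)-1-{(2R)-4-(acetoxymethyl)-2-[(1Z)-4-(1,3-dioxolan-2-yl)-2-methylbut-1-en-1-yl]-5-oxo-2,5-dihydrofuran-3-yl}-3-bromobut-3-en-1-yl acetate
Product: 21 (1S)-1-{(2R)-4-(acetoxymethyl)-2-[(1Z)-2-methyl-5-oxopent-1-en-1-yl]-5-oxo-2,5-dihydrofuran-3-yl}-3-bromobut-3-en-1-yl acetate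
Conditions: pyridinium p-toluenesulfonate, acetone/H2O, 55 °C
Reagents that add atoms: water, O
Why: Mild acid-catalysed acetal hydrolysis frees the C1 aldehyde while the acetates, the lactone and the alkenyl bromide are stable.

Step 11
Reactants: 21 (1S)-1-{(2R)-4-(acetoxymethyl)-2-[(1Z)-2-methyl-5-oxopent-1-en-1-yl]-5-oxo-2,5-dihydrofuran-3-yl}-3-bromobut-3-en-1-yl acetate
Product: 23 8alpha,13-diacetoxy-1beta-hydroxygermacra-4,7(11),10(14)-trien-6alpha,12-olide, via alkenylchromium dichloride 22 (not isolated)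
Conditions: CrCl2 (excess), NiCl2 (cat.), N-[2-(4-isopropyl-4,5-dihydrooxazol-2-yl)phenyl]methanesulfonamide (enantiomer directing Si-face addition), Et3N, THF, rt, slow addition to 2 mM
Reagents that add atoms: none
Why: Zerovalent nickel inserts into the C10–Br bond, the alkenyl group passes to trivalent chromium, and the alkenylchromium adds to the C1 aldehyde; the closest known reaction type is the Nozaki–Hiyama–Kishi macrocyclization that forms a CH(OH)–C(=CH2) unit in medium and large rings. The ten-membered carbocycle C1–C10 closes in a 10-exo-trig addition, the aldehyde oxygen staying outside the ring. The new C1 stereocentre is controlled by the chiral sulfonamide on chromium, which should deliver C10 to the Si face and give 1R. The step needs chemoselectivity for the alkenyl bromide over the two allylic acetates and the butenolide, which the mild divalent chromium reductant and the small amount of nickel should secure. It also needs ring closure over oligomerization, which high dilution, the cis C4=C5 bond and the planar butenolide (both turn elements) favour. The unprotected target should result directly.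

Compound list
1 | but-2-yn-1-ol | CC#CCO | starting material
2 | sodium 2,2-bis(2-methoxyethoxy)-3-methyl-2,5-dihydro-1,2-oxaaluminol-2-uide (cyclic sodium alkenylaluminate) | CC1=CCO[Al-]1(OCCOC)OCCOC.[Na+] | intermediate
3 | (2Z)-3-bromobut-2-en-1-ol | OC/C=C(/C)Br | intermediate
4 | (2Z)-3-bromobut-2-enal | O=C/C=C(/C)Br | intermediate
5 | methyl prop-2-ynoate | C#CC(=O)OC | starting material
6 | methyl 3-(methylzincio)prop-2-ynoate (methylzinc acetylide) | C[Zn]C#CC(=O)OC | intermediate
7 | methyl (4R,5Z)-6-bromo-4-hydroxyhept-5-en-2-ynoate | COC(=O)C#C[C@H](O)/C=C(/C)Br | intermediate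
8 | methyl (2E,4R,5Z)-6-bromo-3-ethenyl-4-hydroxy-2-iodohepta-2,5-dienoate | COC(=O)/C(I)=C(/C=C)[C@H](O)/C=C(/C)Br | intermediate
9 | (5R)-5-[(1Z)-2-bromoprop-1-en-1-yl]-4-ethenyl-3-iodofuran-2(5H)-one | C=CC1=C(I)C(=O)O[C@@H]1/C=C(/C)Br | intermediate
10 | (5R)-5-[(1Z)-2-bromoprop-1-en-1-yl]-4-ethenyl-3-(hydroxymethyl)furan-2(5H)-one | C=CC1=C(CO)C(=O)O[C@@H]1/C=C(/C)Br | intermediate
11 | (5R)-5-[(1Z)-2-bromoprop-1-en-1-yl]-3-{[(tert-butyldimethylsilyl)oxy]methyl}-4-ethenylfuran-2(5H)-one | C=CC1=C(CO[Si](C)(C)C(C)(C)C)C(=O)O[C@@H]1/C=C(/C)Br | intermediate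
12 | (5R)-5-[(1Z)-2-bromoprop-1-en-1-yl]-3-{[(tert-butyldimethylsilyl)oxy]methyl}-4-(1,2-dihydroxyethyl)furan-2(5H)-one (epimers at the carbinol) | OCC(O)C1=C(CO[Si](C)(C)C(C)(C)C)C(=O)O[C@@H]1/C=C(/C)Br | intermediate
13 | (2R)-2-[(1Z)-2-bromoprop-1-en-1-yl]-4-{[(tert-butyldimethylsilyl)oxy]methyl}-5-oxo-2,5-dihydrofuran-3-carbaldehyde | O=CC1=C(CO[Si](C)(C)C(C)(C)C)C(=O)O[C@@H]1/C=C(/C)Br | intermediate
14 | [2-(1,3-dioxolan-2-yl)ethyl]zinc bromide | Br[Zn]CCC1OCCO1 | starting material
15 | (2R)-4-{[(tert-butyldimethylsilyl)oxy]methyl}-2-[(1Z)-4-(1,3-dioxolan-2-yl)-2-methylbut-1-en-1-yl]-5-oxo-2,5-dihydrofuran-3-carbaldehyde | O=CC1=C(CO[Si](C)(C)C(C)(C)C)C(=O)O[C@@H]1/C=C(/C)CCC2OCCO2 | intermediate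
16 | 2,3-dibromoprop-1-ene | C=C(Br)CBr | starting material
17 | (2-bromoprop-2-en-1-yl)chromium dichloride | C=C(Br)C[Cr](Cl)Cl | intermediate
18 | (5R)-4-[(1S)-3-bromo-1-hydroxybut-3-en-1-yl]-3-{[(tert-butyldimethylsilyl)oxy]methyl}-5-[(1Z)-4-(1,3-dioxolan-2-yl)-2-methylbut-1-en-1-yl]furan-2(5H)-one | C=C(Br)C[C@H](O)C1=C(CO[Si](C)(C)C(C)(C)C)C(=O)O[C@@H]1/C=C(/C)CCC2OCCO2 | intermediate
19 | (5R)-4-[(1S)-3-bromo-1-hydroxybut-3-en-1-yl]-5-[(1Z)-4-(1,3-dioxolan-2-yl)-2-methylbut-1-en-1-yl]-3-(hydroxymethyl)furan-2(5H)-one | C=C(Br)C[C@H](O)C1=C(CO)C(=O)O[C@@H]1/C=C(/C)CCC2OCCO2 | intermediate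
20 | (1S)-1-{(2R)-4-(acetoxymethyl)-2-[(1Z)-4-(1,3-dioxolan-2-yl)-2-methylbut-1-en-1-yl]-5-oxo-2,5-dihydrofuran-3-yl}-3-bromobut-3-en-1-yl acetate | C=C(Br)C[C@H](OC(C)=O)C1=C(COC(C)=O)C(=O)O[C@@H]1/C=C(/C)CCC2OCCO2 | intermediate
21 | (1S)-1-{(2R)-4-(acetoxymethyl)-2-[(1Z)-2-methyl-5-oxopent-1-en-1-yl]-5-oxo-2,5-dihydrofuran-3-yl}-3-bromobut-3-en-1-yl acetate | C=C(Br)C[C@H](OC(C)=O)C1=C(COC(C)=O)C(=O)O[C@@H]1/C=C(/C)CCC=O | intermediate
22 | alkenylchromium dichloride derived from 21 (chromium in place of bromine at C10) | C=C([Cr](Cl)Cl)C[C@H](OC(C)=O)C1=C(COC(C)=O)C(=O)O[C@@H]1/C=C(/C)CCC=O | intermediate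
23 | 8alpha,13-diacetoxy-1beta-hydroxygermacra-4,7(11),10(14)-trien-6alpha,12-olide | C=C1C[C@H](OC(C)=O)C2=C(COC(C)=O)C(=O)O[C@@H]2/C=C(/C)CC[C@H]1O | target

Total step count: 11. Longest linear sequence: 11 steps (from 1).

Steps most likely to fail

Step 11. The macrocyclic alkenylchromium addition may show poor facial selectivity at C1, because the ring conformation can override the ligand, and it may lose material to intermolecular coupling. The fallback sets out from 21 and sets C1 after ring closure instead of during it. Ligand-free CrCl2/NiCl2 cyclization at high dilution should give the allylic alcohols as a C1 mixture that contains the 1-epimeric alcohol F1. Oxidation of the mixture with MnO2 should give the macrocyclic enone F2, and oxazaborolidine-catalysed (CBS) 1,2-reduction with catecholborane should then deliver the 1R alcohol. The route is rejoined at 23.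

Step 4. The alkenylcopper may isomerize through its allenolate before iodine captures it, or it may be protonated instead of iodinated; either way the iodobutenolide is lost. The fallback sets out from 4 and brings in C13 with the alkyne instead of by coupling. Alkynylation under the step 3 conditions with tert-butyldimethyl(prop-2-yn-1-yloxy)silane should give (4R,5Z)-6-bromo-1-[(tert-butyldimethylsilyl)oxy]hept-5-en-2-yn-4-ol F3. Hydroxyl-directed anti-carbomagnesiation of F3 with CH2=CHMgCl, followed by capture of the alkenylmagnesium with CO2, should lactonize directly to 11, where the route is rejoined.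

Step 7. The organozinc may add to the very electrophilic C8 aldehyde, or the formyl butenolide may decompose during the cross-coupling. The fallback sets out from 13 and masks the aldehyde first. HC(OMe)3 and pyridinium p-toluenesulfonate in MeOH should give the dimethyl acetal F4. Negishi coupling of F4 with {3-[(4-methoxybenzyl)oxy]propyl}zinc bromide under Pd(PtBu3)2 catalysis should give the coupled acetal F5, and mild aqueous acid should then free only the C8 aldehyde F6. The chromium-mediated 2-bromoallylation of step 8 should give the homoallylic alcohol F7, and HF·pyridine followed by Ac2O as in step 9 should give the diacetate F8. DDQ should remove the 4-methoxybenzyl group to give the primary alcohol F9, and oxidation with TEMPO/PhI(OAc)2 returns to the route at 21.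

Further compounds
F1 | step 11 | 8alpha,13-diacetoxy-1alpha-hydroxygermacra-4,7(11),10(14)-trien-6alpha,12-olide (C1 epimer of 23) | C=C1C[C@H](OC(C)=O)C2=C(COC(C)=O)C(=O)O[C@@H]2/C=C(/C)CC[C@@H]1O
F2 | step 11 | 8alpha,13-diacetoxy-1-oxogermacra-4,7(11),10(14)-trien-6alpha,12-olide | C=C1C[C@H](OC(C)=O)C2=C(COC(C)=O)C(=O)O[C@@H]2/C=C(/C)CCC1=O
F3 | step 4 | (4R,5Z)-6-bromo-1-[(tert-butyldimethylsilyl)oxy]hept-5-en-2-yn-4-ol | CC(C)(C)[Si](C)(C)OCC#C[C@H](O)/C=C(/C)Br
F4 | step 7 | (5R)-5-[(1Z)-2-bromoprop-1-en-1-yl]-3-{[(tert-butyldimethylsilyl)oxy]methyl}-4-(dimethoxymethyl)furan-2(5H)-one | COC(OC)C1=C(CO[Si](C)(C)C(C)(C)C)C(=O)O[C@@H]1/C=C(/C)Br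
F5 | step 7 | (5R)-3-{[(tert-butyldimethylsilyl)oxy]methyl}-4-(dimethoxymethyl)-5-{(1Z)-5-[(4-methoxybenzyl)oxy]-2-methylpent-1-en-1-yl}furan-2(5H)-one | COC(OC)C1=C(CO[Si](C)(C)C(C)(C)C)C(=O)O[C@@H]1/C=C(/C)CCCOCc2ccc(OC)cc2
F6 | step 7 | (2R)-4-{[(tert-butyldimethylsilyl)oxy]methyl}-2-{(1Z)-5-[(4-methoxybenzyl)oxy]-2-methylpent-1-en-1-yl}-5-oxo-2,5-dihydrofuran-3-carbaldehyde | O=CC1=C(CO[Si](C)(C)C(C)(C)C)C(=O)O[C@@H]1/C=C(/C)CCCOCc2ccc(OC)cc2
F7 | step 7 | (5R)-4-[(1S)-3-bromo-1-hydroxybut-3-en-1-yl]-3-{[(tert-butyldimethylsilyl)oxy]methyl}-5-{(1Z)-5-[(4-methoxybenzyl)oxy]-2-methylpent-1-en-1-yl}furan-2(5H)-one | C=C(Br)C[C@H](O)C1=C(CO[Si](C)(C)C(C)(C)C)C(=O)O[C@@H]1/C=C(/C)CCCOCc2ccc(OC)cc2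
F8 | step 7 | (1S)-1-[(2R)-4-(acetoxymethyl)-2-{(1Z)-5-[(4-methoxybenzyl)oxy]-2-methylpent-1-en-1-yl}-5-oxo-2,5-dihydrofuran-3-yl]-3-bromobut-3-en-1-yl acetate | C=C(Br)C[C@H](OC(C)=O)C1=C(COC(C)=O)C(=O)O[C@@H]1/C=C(/C)CCCOCc2ccc(OC)cc2
F9 | step 7 | (1S)-1-{(2R)-4-(acetoxymethyl)-2-[(1Z)-5-hydroxy-2-methylpent-1-en-1-yl]-5-oxo-2,5-dihydrofuran-3-yl}-3-bromobut-3-en-1-yl acetate | C=C(Br)C[C@H](OC(C)=O)C1=C(COC(C)=O)C(=O)O[C@@H]1/C=C(/C)CCCO
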